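The pyranone ring of the coumarin (O1–C2–C3–C4–C4a–C8a) is a cyclised cis-2-hydroxycinnamic acid. It is therefore cut at the O1–C2 ester bond and the C3=C4 alkene: C2 and C3 come from (triphenylphosphoranylidene)ketene, C4 from the formyl carbon of a salicylaldehyde. In one operation the phenol adds to the cumulated ylide and the ester ylide so formed olefinates the neighbouring aldehyde, which closes the ring as the last skeletal event. The precursor is 2-hydroxy-5-methoxybenzaldehyde carrying at O4 the complete (2E,4R) chain, its secondary hydroxyl masked as a TBS ether and its tertiary hydroxyl as a TES ether. The 4R centre is set by oxazaborolidine-catalysed reduction of an enone.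

Key step: step 9

Remark: chain locants 1'–8' count from the ether CH2; the only stereocentre is C4' (R) and the alkene C2'=C3' is E.

Step 1
Reactants: 1 prenyl acetate (3-methylbut-2-en-1-yl acetate)
Product: 2 (2E)-3-methyl-4-oxobut-2-en-1-yl acetate
Conditions: SeO2 (1.1 equiv), 1,4-dioxane, 90 °C
Reagents that add atoms: selenium dioxide, O=[Se]=O
Why: Riley allylic oxidation, in which the ene reaction and [2,3]-sigmatropic shift of SeO2 attack the (E)-methyl group of the trisubstituted alkene and carry it on to the conjugated (E)-aldehyde while the acetate is inert.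

Step 2
Reactants: 3 4-bromo-2-methylbutan-2-ol
Product: 4 [(4-bromo-2-methylbutan-2-yl)oxy]triethylsilane
Conditions: TESOTf, 2,6-lutidine, CH2Cl2, 0 °C
Reagents that add atoms: triethylsilyl trifluoromethanesulfonate (TESOTf), CC[Si](CC)(CC)OS(=O)(=O)C(F)(F)F
Why: Silyl triflate silylation, since the triflate with a hindered pyridine base is reactive enough for a tertiary alcohol and the primary bromide is not touched at 0 °C.

Step 3
Reactants: 4 [(4-bromo-2-methylbutan-2-yl)oxy]triethylsilane, 2 (2E)-3-methyl-4-oxobut-2-en-1-yl acetate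
Product: 6 rac-(2E)-4-hydroxy-3,7-dimethyl-7-(triethylsilyloxy)oct-2-en-1-yl acetate, via Grignard reagent 5 (not isolated)
Conditions: Mg turnings, THF, 40 °C; the solution of 5 (1.1 equiv) added to 2, THF, −78 °C; pH 7 aqueous quench
Reagents that add atoms: none
Why: Grignard 1,2-addition, in which the organomagnesium reagent should attack the aldehyde far faster than the acetate at −78 °C and the α-methyl group disfavours conjugate addition; the new carbinol centre is formed without control and is erased in step 4.

Step 4
Reactants: 6 rac-(2E)-4-hydroxy-3,7-dimethyl-7-(triethylsilyloxy)oct-2-en-1-yl acetate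
Product: 7 (2E)-3,7-dimethyl-4-oxo-7-(triethylsilyloxy)oct-2-en-1-yl acetate
Conditions: Dess–Martin periodinane (DMP), pyridine, CH2Cl2, 0 °C → rt
Reagents that add atoms: none
Why: Dess–Martin oxidation of the secondary allylic alcohol to the enone under pyridine-buffered, near-neutral conditions that spare the silyl ether, the acetate and the alkene geometry.

Step 5
Reactants: 7 (2E)-3,7-dimethyl-4-oxo-7-(triethylsilyloxy)oct-2-en-1-yl acetate
Product: 8 (2E,4R)-4-hydroxy-3,7-dimethyl-7-(triethylsilyloxy)oct-2-en-1-yl acetate
Conditions: (S)-2-methyl-CBS-oxazaborolidine [(3aS)-1-methyl-3,3-diphenyltetrahydro-1H,3H-pyrrolo[1,2-c][1,3,2]oxazaborole] (0.2 equiv), BH3·SMe2 (0.7 equiv), THF, −30 °C; MeOH quench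
Reagents that add atoms: none
Why: Corey–Bakshi–Shibata reduction, in which the ketone binds to the ring boron with its bulkier α-methylalkenyl arm turned away from the catalyst and hydride passes from the nitrogen-bound borane through a six-membered transition state, so that the (S)-catalyst should give the 4R alcohol (the sense known for aryl and alkenyl alkyl ketones) by 1,2-reduction without touching the acetate.

Step 6
Reactants: 8 (2E,4R)-4-hydroxy-3,7-dimethyl-7-(triethylsilyloxy)oct-2-en-1-yl acetate
Product: 9 (2E,4R)-4-(tert-butyldimethylsilyloxy)-3,7-dimethyl-7-(triethylsilyloxy)oct-2-en-1-yl acetate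
Conditions: TBSOTf, 2,6-lutidine, CH2Cl2, −78 → 0 °C
Reagents that add atoms: tert-butyldimethylsilyl trifluoromethanesulfonate (TBSOTf), CC(C)(C)[Si](C)(C)OS(=O)(=O)C(F)(F)F
Why: Silyl triflate silylation of the hindered secondary allylic alcohol, in which no bond to C4 is broken and the R configuration is therefore kept.

Step 7
Reactants: 9 (2E,4R)-4-(tert-butyldimethylsilyloxy)-3,7-dimethyl-7-(triethylsilyloxy)oct-2-en-1-yl acetate
Product: 10 (2E,4R)-4-(tert-butyldimethylsilyloxy)-3,7-dimethyl-7-(triethylsilyloxy)oct-2-en-1-ol
Conditions: K2CO3 (0.2 equiv), MeOH, 0 °C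
Reagents that add atoms: none
Why: Base-catalysed transesterification (methanolysis) removes the primary acetate, both silyl ethers being stable to carbonate in methanol and the E geometry keeping the TBS group out of reach of the new hydroxyl.

Step 8
Reactants: 10 (2E,4R)-4-(tert-butyldimethylsilyloxy)-3,7-dimethyl-7-(triethylsilyloxy)oct-2-en-1-ol, 11 2,4-dihydroxy-5-methoxybenzaldehyde
Product: 12 4-{[(2E,4R)-4-(tert-butyldimethylsilyloxy)-3,7-dimethyl-7-(triethylsilyloxy)oct-2-en-1-yl]oxy}-2-hydroxy-5-methoxybenzaldehyde
Conditions: PPh3, DIAD, THF, 0 °C → rt (11 in 1.3-fold excess)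
Reagents that add atoms: none
Why: Mitsunobu etherification, in which the activated primary allylic alcohol is displaced at C1' by the more acidic 4-hydroxyl (para to the formyl group) while the 2-hydroxyl is tied up in a hydrogen bond to the aldehyde, and attack at the fully substituted C3' end is sterically blocked, so alkene geometry and the C4' centre are unchanged.

Step 9
Reactants: 12 4-{[(2E,4R)-4-(tert-butyldimethylsilyloxy)-3,7-dimethyl-7-(triethylsilyloxy)oct-2-en-1-yl]oxy}-2-hydroxy-5-methoxybenzaldehyde, 13 (triphenylphosphoranylidene)ketene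
Product: 15 7-{[(2E,4R)-4-(tert-butyldimethylsilyloxy)-3,7-dimethyl-7-(triethylsilyloxy)oct-2-en-1-yl]oxy}-6-methoxy-2H-chromen-2-one, via aryl ester ylide 14 (not isolated)
Conditions: 13 (1.3 equiv), dry toluene (about 0.02 M), 90–110 °C, N2
Reagents that add atoms: none
Why: Proton transfer from the phenol of 12 to the ylide carbon of 13 and collapse of the phenoxide onto the ketene carbon should give ester ylide 14 (new O1–C2 bond), whose nucleophilic carbon then adds to the adjacent formyl group and, through an oxaphosphetane, loses Ph3PO to leave the C3=C4 double bond. The closest known reaction type is the coumarin synthesis from ortho-hydroxybenzaldehydes and ketenylidenetriphenylphosphorane, that is O-acylation followed by intramolecular Wittig olefination. The pyranone ring closes in the C–C bond-forming event by 6-exo-trig attack on the aldehyde carbon, and the six-membered ring allows only the cis C3=C4 alkene. No stereocentre is created, and the C4' centre and the C2'=C3' alkene lie far from the reacting atoms and are not exposed to acid or base. The step needs chemoselectivity for the phenol, which the silylation of both side-chain hydroxyls secures by leaving the phenol as the only O–H group, and it needs intra- over intermolecular olefination, which the ortho arrangement and dilution secure. The temperature stays well below that at which an aryl allyl ether undergoes Claisen rearrangement.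

Step 10
Reactants: 15 7-{[(2E,4R)-4-(tert-butyldimethylsilyloxy)-3,7-dimethyl-7-(triethylsilyloxy)oct-2-en-1-yl]oxy}-6-methoxy-2H-chromen-2-one
Product: 16 7-{[(2E,4R)-4,7-dihydroxy-3,7-dimethyloct-2-en-1-yl]oxy}-6-methoxy-2H-chromen-2-one
Conditions: Bu4NF, AcOH (1:1), THF, rt → 45 °C
Reagents that add atoms: none
Why: Fluoride-mediated desilylation driven by Si–F bond formation should cleave both silyl ethers at silicon, so the C4'–O bond and the R configuration are kept, and acetic acid buffering protects the lactone and the allylic aryl ether.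

Compound list
1 | prenyl acetate (3-methylbut-2-en-1-yl acetate) | CC(C)=CCOC(C)=O | starting material
2 | (2E)-3-methyl-4-oxobut-2-en-1-yl acetate | CC(=O)OC/C=C(\C)C=O | intermediate
3 | 4-bromo-2-methylbutan-2-ol | CC(C)(O)CCBr | starting material
4 | [(4-bromo-2-methylbutan-2-yl)oxy]triethylsilane | CC[Si](CC)(CC)OC(C)(C)CCBr | intermediate
5 | [3-methyl-3-(triethylsilyloxy)butyl]magnesium bromide | CC[Si](CC)(CC)OC(C)(C)CC[Mg]Br | intermediate (not isolated)
6 | rac-(2E)-4-hydroxy-3,7-dimethyl-7-(triethylsilyloxy)oct-2-en-1-yl acetate | CC(=O)OC/C=C(\C)C(O)CCC(C)(C)O[Si](CC)(CC)CC | intermediate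
7 | (2E)-3,7-dimethyl-4-oxo-7-(triethylsilyloxy)oct-2-en-1-yl acetate | CC(=O)OC/C=C(\C)C(=O)CCC(C)(C)O[Si](CC)(CC)CC | intermediate
8 | (2E,4R)-4-hydroxy-3,7-dimethyl-7-(triethylsilyloxy)oct-2-en-1-yl acetate | CC(=O)OC/C=C(\C)[C@H](O)CCC(C)(C)O[Si](CC)(CC)CC | intermediate
9 | (2E,4R)-4-(tert-butyldimethylsilyloxy)-3,7-dimethyl-7-(triethylsilyloxy)oct-2-en-1-yl acetate | CC(=O)OC/C=C(\C)[C@H](O[Si](C)(C)C(C)(C)C)CCC(C)(C)O[Si](CC)(CC)CC | intermediate
10 | (2E,4R)-4-(tert-butyldimethylsilyloxy)-3,7-dimethyl-7-(triethylsilyloxy)oct-2-en-1-ol | OC/C=C(\C)[C@H](O[Si](C)(C)C(C)(C)C)CCC(C)(C)O[Si](CC)(CC)CC | intermediate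
11 | 2,4-dihydroxy-5-methoxybenzaldehyde | COc1cc(C=O)c(O)cc1O | starting material
12 | 4-{[(2E,4R)-4-(tert-butyldimethylsilyloxy)-3,7-dimethyl-7-(triethylsilyloxy)oct-2-en-1-yl]oxy}-2-hydroxy-5-methoxybenzaldehyde | COc1cc(C=O)c(O)cc1OC/C=C(\C)[C@H](O[Si](C)(C)C(C)(C)C)CCC(C)(C)O[Si](CC)(CC)CC | intermediate
13 | (triphenylphosphoranylidene)ketene | O=C=C=P(c1ccccc1)(c1ccccc1)c1ccccc1 | starting material
14 | 2-formyl-4-methoxy-5-{[(2E,4R)-4-(tert-butyldimethylsilyloxy)-3,7-dimethyl-7-(triethylsilyloxy)oct-2-en-1-yl]oxy}phenyl (triphenylphosphoranylidene)acetate | COc1cc(C=O)c(OC(=O)C=P(c2ccccc2)(c2ccccc2)c2ccccc2)cc1OC/C=C(\C)[C@H](O[Si](C)(C)C(C)(C)C)CCC(C)(C)O[Si](CC)(CC)CC | intermediate (not isolated)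
15 | 7-{[(2E,4R)-4-(tert-butyldimethylsilyloxy)-3,7-dimethyl-7-(triethylsilyloxy)oct-2-en-1-yl]oxy}-6-methoxy-2H-chromen-2-one | COc1cc2ccc(=O)oc2cc1OC/C=C(\C)[C@H](O[Si](C)(C)C(C)(C)C)CCC(C)(C)O[Si](CC)(CC)CC | intermediate
16 | 7-{[(2E,4R)-4,7-dihydroxy-3,7-dimethyloct-2-en-1-yl]oxy}-6-methoxy-2H-chromen-2-one | COc1cc2ccc(=O)oc2cc1OC/C=C(\C)[C@H](O)CCC(C)(C)O | target

Total step count: 10
Longest linear sequence: 9 steps (steps 1 and 3–10; the arm through step 2 is equally long)

Steps most likely to fail

Step 9. The hydrogen-bonded phenol may add to the cumulated ylide too slowly, so that hydrolysis or self-condensation of the ylide, or olefination between two molecules, outruns ring closure. The fallback gives up the late ring construction and forms the ether bond last on a ready-made pyranone. Alcohol 10 is coupled under Mitsunobu conditions (PPh3, DIAD, THF, 0 °C → rt) with commercial scopoletin (7-hydroxy-6-methoxy-2H-chromen-2-one, COc1cc2ccc(=O)oc2cc1O), whose single acidic hydroxyl also removes the regiochemical question. It sets out from 10 and comes back to the route at 15; no compound outside the list is made (none F0).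

Step 5. Facial discrimination in the hydride transfer may be insufficient if the two ketone arms are not differentiated well enough, and hydroboration of the alkene may compete. The fallback replaces asymmetric reduction by resolution. Racemic alcohol 6 is subjected to Sharpless kinetic resolution (Ti(OiPr)4, L-(+)-diisopropyl tartrate, t-BuOOH (0.6 equiv), 4 Å molecular sieves, CH2Cl2, −20 °C). By the usual rule the 4S enantiomer should be epoxidised fast to the erythro epoxy alcohol [(2S,3S)-3-[(1S)-1-hydroxy-4-methyl-4-(triethylsilyloxy)pentyl]-3-methyloxiran-2-yl]methyl acetate F1, which is removed by chromatography, and the unreacted 4R alcohol is 8. It sets out from 6 and comes back at 8, so steps 4 and 5 are no longer needed.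

Step 8. Regiocontrol between the two phenolic hydroxyls may be lost, with ether formation at the chelated 2-hydroxyl or at both. The fallback is an alkylation with a discrete electrophile and a base too weak to deprotonate the chelated phenol. Alcohol 10 is converted by an Appel reaction (CBr4, PPh3, 2,6-lutidine, CH2Cl2, −20 → 0 °C) into (2E,4R)-1-bromo-4-(tert-butyldimethylsilyloxy)-3,7-dimethyl-7-(triethylsilyloxy)oct-2-ene F2, which then alkylates 11 with CsHCO3 in MeCN at 60 °C. It sets out from 10 and comes back at 12.

Further compounds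
F0 | step 9 | none | none
F1 | step 5 | [(2S,3S)-3-[(1S)-1-hydroxy-4-methyl-4-(triethylsilyloxy)pentyl]-3-methyloxiran-2-yl]methyl acetate | CC(=O)OC[C@@H]1O[C@@]1(C)[C@@H](O)CCC(C)(C)O[Si](CC)(CC)CC
F2 | step 8 | (2E,4R)-1-bromo-4-(tert-butyldimethylsilyloxy)-3,7-dimethyl-7-(triethylsilyloxy)oct-2-ene | BrC/C=C(\C)[C@H](O[Si](C)(C)C(C)(C)C)CCC(C)(C)O[Si](CC)(CC)CC
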